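Ring labels used throughout: ring A is the benzoyl ring that keeps the free 4-hydroxyl, ring B the ring that keeps the free carboxylic acid. In each ring C1 bears the carboxyl carbon, C2 the methoxy group, C4 the second oxygen and C6 the pentyl chain.

## The problem

4-O-Demethylplanaic acid (18) is a depside: two copies of one 4-oxy-2-methoxy-6-pentylbenzoic acid are joined by an aryl ester between the carboxyl group of ring A and the 4-oxygen of ring B. There is no stereocenter, so the task is regiochemistry on two 1,2,3,5-tetrasubstituted benzene rings and the order in which acyl–oxygen bonds are made and broken. The two oxygens of each ring must end up different (methyl ether at C2, free or acylated oxygen at C4), which a resorcylate starting material delivers only through a selective alkylation. Each carboxyl carbon sits between a methoxy group and a pentyl chain, so ester cleavage and depside esterification at these carbonyls are both sterically slowed. The inter-ring aryl ester is an activated ester, and the electron-rich benzoic acids lose CO2 in hot acid, so the final unmasking must be neutral. That points to benzyl groups and hydrogenolysis. The feature that allows a short route is that C1 (ester), C2 (OMe), C3 and C6 (pentyl) of either ring are C5, C4, C3 and C6 of a 4-methoxy-6-pentylpyran-2-one-5-carboxylate. Only C4 with its oxygen and C5 are missing, and these are the two carbons of a ketene acetal. Because the rings are identical, one ring synthesis supplies both.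

## Retrosynthesis

**Unmasking.** The last operation cuts the two O–CH2Ph bonds of 17, the depside with a benzyl ether on O4 of ring A and a benzyl ester on ring B. Benzyl is preferred to a methyl ester on ring B, because a final saponification or dealkylation would have to spare the activated aryl ester, whereas hydrogenolysis is neutral and removes both groups at once. Compound 17 is no simpler in skeleton than 18, but it has no acidic hydrogen and is the form in which the halves can be joined.

**Depside ester.** Cutting the C(=O)–O bond between the rings divides 17 into acid 13 and phenol 15, two derivatives of one arene. The neighbouring cut, through ring A with the ester already in place, is weighed under Alternative 1. The forward reaction must acylate a phenol with an acid whose carbonyl is flanked on both sides. Because 13 is electron-rich, its mixed anhydride 16 should ionise to a linear acylium ion that is not hindered. In 15 the carboxyl group is already a benzyl ester, so the phenol oxygen is the only nucleophile.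

**Both halves from one arene.** Phenol 15 is cut at the O–CH2Ph bond of its ester to hydroxy acid 14, 14 at the aryl O–CH2Ph bond to 13, and 13 at the ester O–CH3 bond to methyl ester 12. None of the forward steps attacks the crowded carbonyl carbon: iodide attacks the ester methyl group of 12, hydrogenolysis frees the phenol, and the carboxylate of 14 is alkylated on oxygen. The one demand is that the carboxylate, not the phenol, is alkylated, which a weak base secures. After this the whole problem rests on one benzoate, 12.

**Ring synthesis (key disconnection).** In 12 the bonds C3–C4 and C5–C6 are cut. Read backwards, benzyl alcohol 7 is added across C4–C5 to give cyclohexadiene 11, the lactone bridge is restored between C3 and C6 to give bicycle 10, and a retro-[4+2] step divides 10 into pyranone 5 and ketene acetal 9. This is preferred to alkylating a resorcylate because the C2 oxygen arrives as the methyl ether of 5 and the C4 oxygen as a benzyl ether from 9. The two are different from the moment the ring exists, and the benzyl group is the protecting group the endgame needs. The precursors are a monocyclic lactone and a two-carbon reagent. The forward reaction must bond the CH2 terminus of 9 to C6 of 5 and not to C3, which the C5 ester and lactone carbonyl dictate. It must also overcome the lower reactivity of a diene carrying a 4-methoxy group. This is met from within the step: a hot, concentrated solution of 5 with an excess of freshly made 9.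

**Pyranone.** Pyranone 5 is cut at the O–CH3 bond to the vinylogous acid 4, 4 at the lactone O1–C2 bond to the acyclic tricarbonyl compound 3, and 3 at the bond between its central carbon and the hexanoyl carbonyl to diester 1 and acid chloride 2. All ring carbons and the pentyl chain come from these two bulk chemicals. Only one six-membered lactone can form from 3, so the cyclisation has no regiochemical choice. The methylation must take the 4-oxygen and not the lactone carbonyl oxygen.

**Ketene acetal.** Acetal 9 is cut at the C=C bond to bromo acetal 8 (dehydrobromination), and 8 at its two acetal C–O bonds to bromo acetal 6 and benzyl alcohol 7 (acetal exchange). Compound 9 is acid- and moisture-sensitive, so it is made last and used at once.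

## Roads not taken

**Alternative 1:** The cut runs through ring A at C1–C2 and C5–C6, with the depside ester already present. Phenol 15 would be acylated with oct-2-ynoic acid A4 to give benzyl 2-methoxy-4-(oct-2-ynoyloxy)-6-pentylbenzoate A2. The diene 1,1-dimethoxy-3-(trimethylsilyloxy)buta-1,3-diene A3 would then add across the triple bond, its CH2 terminus to the pentyl-bearing alkyne carbon. Loss of one methoxy group and of the silyl group from the adduct gives benzyl 4-[(4-hydroxy-2-methoxy-6-pentylbenzoyl)oxy]-2-methoxy-6-pentylbenzoate A1, one hydrogenolysis from 18.
- Merits: the inter-ring ester is made with an unhindered alkynoic acid, so the hindered esterification of the chosen plan (step 10) is avoided. Ring A emerges with its 4-hydroxyl free and its 2-methoxy group in place, so it needs no protecting group and no cleavage of a hindered ester. In these two respects this road is better.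
- Weak points: an alkynoate with an alkyl group on its β-carbon is a sluggish dienophile and A3 is hydrolytically fragile. The aryl ester of A2 is activated and is exposed to the alcohol set free on aromatisation. The ring synthesis is carried out on the most advanced intermediate.
- Comparison: phenol 15 still has to be made by a separate arene synthesis, so the identity of the two rings is not exploited and the step count is not lower. The chosen plan sets against it a single ring synthesis, done early on simple material, that feeds both halves.

**Alternative 2:** The cut removes the pentyl and carboxyl groups from an intact, already dioxygenated ring. (3-Fluoro-5-methoxyphenoxy)tri(propan-2-yl)silane A6 would be lithiated between fluorine and methoxy and would lose fluoride to give the aryne 3-methoxy-5-[tri(propan-2-yl)silyloxy]benzyne A8. Pentylmagnesium bromide A7 adds at the aryne carbon remote from the methoxy group, and the arylmagnesium next to the methoxy group is carboxylated to 2-methoxy-6-pentyl-4-[tri(propan-2-yl)silyloxy]benzoic acid A5.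
- Merits: the ring is bought, the oxygens are different from the start, and the hindered acid is obtained free, so no ester has to be cleaved. Counting the later protecting-group steps, this road is clearly shorter than the chosen one.
- Weak points: three selectivities must hold in one flask (site of lithiation, direction of fluoride loss, direction of Grignard addition). The aryne can also be intercepted by the aryllithium it came from or by the base. The whole operation is cryogenic and sensitive to the order and rate of addition.
- Comparison: the chosen plan concedes step count. It sets against this the fact that every substituent position is fixed by connectivity, not by competing rates, and that it uses bulk starting materials and thermal chemistry that scale without special equipment.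

**Alternative 3:** The cut takes the ring apart into a vinylketene and an alkyne. Irradiation of methyl (E)-3-(2-diazoacetyl)oct-2-enoate A10 triggers a Wolff rearrangement to a vinylketene, which adds benzyl ethynyl ether A11 in a [2+2] sense. The 4-vinylcyclobutenone opens and recloses by 6π electrocyclisation (Danheiser benzannulation) to methyl 4-(benzyloxy)-2-hydroxy-6-pentylbenzoate A9.
- Merits: the regiochemistry is locked by the mechanism, the ring forms under milder heating than a pyranone cycloaddition needs, and one arene again serves both rings.
- Weak points: A9 still needs O-methylation to reach 12. A10 requires a longer preparation that ends with diazo chemistry. A11 rearranges thermally near room temperature and must be made and used cold. The photochemical step limits scale.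
- Comparison: this road is the more secure in regiochemistry and the gentler thermally. The chosen plan sets against it two fewer operations to 12, no diazo or photochemical step, and the methyl ether already in place when the ring forms.

Key step: step 6

## Route

Step 1
Reactants: 1 dimethyl 3-oxoglutarate (dimethyl 3-oxopentanedioate); 2 hexanoyl chloride
Product: 3 dimethyl 2-hexanoyl-3-oxopentanedioate
Conditions: MgCl2, pyridine, CH2Cl2, 0 °C to rt; aq. HCl work-up
Reagents that add atoms: none
Why: Magnesium-mediated C-acylation of a β-keto ester: the chelated magnesium enolate is acylated on carbon, and the more acidic tricarbonyl product stays chelated, which should prevent a second acylation.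

Step 2
Reactants: 3 dimethyl 2-hexanoyl-3-oxopentanedioate
Product: 4 methyl 4-hydroxy-2-oxo-6-pentyl-2H-pyran-5-carboxylate
Conditions: conc. H2SO4, 0 °C to rt; then ice–water
Reagents that add atoms: none
Why: Acid-promoted lactonisation of a 3,5-dioxo ester: the enol oxygen of the hexanoyl ketone attacks the remote ester with loss of methanol, the only six-membered closure open to 3, and the product is stabilised as the 4-hydroxypyran-2-one.

Step 3
Reactants: 4 methyl 4-hydroxy-2-oxo-6-pentyl-2H-pyran-5-carboxylate
Product: 5 methyl 4-methoxy-2-oxo-6-pentyl-2H-pyran-5-carboxylate
Conditions: Me2SO4, K2CO3, acetone, reflux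
Reagents that add atoms: dimethyl sulfate, COS(=O)(=O)OC
Why: O-Alkylation of a vinylogous carboxylic acid; with dimethyl sulfate and carbonate, 4-hydroxypyran-2-ones are methylated at the 4-oxygen and keep the pyran-2-one form.

Step 4
Reactants: 6 bromoacetaldehyde diethyl acetal (2-bromo-1,1-diethoxyethane); 7 benzyl alcohol
Product: 8 bromoacetaldehyde dibenzyl acetal [1,1-bis(benzyloxy)-2-bromoethane]
Conditions: 7 (2.2 equiv), TsOH·H2O (cat.), neat, 90 °C, EtOH distilled off under reduced pressure
Reagents that add atoms: none
Why: Acid-catalysed acetal exchange, driven to the dibenzyl acetal by removal of the volatile ethanol.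

Step 5
Reactants: 8 bromoacetaldehyde dibenzyl acetal
Product: 9 1,1-bis(benzyloxy)ethene
Conditions: KOtBu, THF, 0 °C to rt; filtration and short-path distillation from base-washed glass
Reagents that add atoms: none
Why: E2 dehydrobromination of an α-bromo acetal, the standard entry to ketene acetals; the hindered alkoxide eliminates and does not substitute, and 9 is used immediately.

Step 6
Reactants: 5 methyl 4-methoxy-2-oxo-6-pentyl-2H-pyran-5-carboxylate; 9 1,1-bis(benzyloxy)ethene
Product: 12 methyl 4-(benzyloxy)-2-methoxy-6-pentylbenzoate, via bicyclic lactone 10 (not isolated), via cyclohexadiene 11 (not isolated)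
Conditions: 9 (3 equiv), toluene (about 1 M in 5), sealed tube, 130 °C
Reagents that add atoms: none
Why: Inverse-electron-demand Diels–Alder reaction of a pyran-2-one with a ketene acetal, the known route from pyran-2-one carboxylates to alkoxybenzoates. The electron-rich CH2 terminus of 9 bonds to C6 of 5 (β to the C5 ester, δ to the lactone carbonyl) and the acetal carbon bonds to C3; whether the bonds form in one asynchronous step or through a short-lived zwitterion, the six-membered carbocycle is closed by [4+2] addition across the diene termini to give the bridged lactone 10. Retro-[4+2] loss of CO2 from 10 gives cyclohexadiene 11, and 1,2-elimination of benzyl alcohol across the former acetal carbon and the CH2 group aromatises it to 12. The selectivity needed is regiochemical, CH2 to C6 and not to C3; the C5 ester and the lactone carbonyl make C6 the electrophilic terminus, and the 4-methoxy group makes C3 the nucleophilic end that matches the oxocarbenium-like acetal carbon. The bridgehead stereocenters of 10 are transient and racemic, so no stereocontrol is required. The 4-methoxy group makes 5 a poorer diene than the usual pyranone esters, so the reaction is run hot and concentrated in 5, which favours the bimolecular cycloaddition over unimolecular thermal rearrangement of the benzyl ketene acetal. The benzyl ether ends on C4 and the methyl ether on C2, so the two oxygens are differentiated by construction.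

Step 7
Reactants: 12 methyl 4-(benzyloxy)-2-methoxy-6-pentylbenzoate
Product: 13 4-(benzyloxy)-2-methoxy-6-pentylbenzoic acid
Conditions: LiI, pyridine, reflux; then 1 M HCl
Reagents that add atoms: none
Why: SN2 dealkylation of a methyl ester by iodide: attack at the methyl carbon avoids the carbonyl carbon shielded by OMe and pentyl, and carboxylate is a far better leaving group than the aryl oxides of the two ethers.

Step 8
Reactants: 13 4-(benzyloxy)-2-methoxy-6-pentylbenzoic acid (the portion destined for ring B)
Product: 14 4-hydroxy-2-methoxy-6-pentylbenzoic acid
Conditions: H2 (1 atm), Pd/C, EtOAc, rt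
Reagents that add atoms: none
Why: Catalytic hydrogenolysis of a benzyl aryl ether; the arene, methyl ether and carboxylic acid are inert under these conditions.

Step 9
Reactants: 14 4-hydroxy-2-methoxy-6-pentylbenzoic acid
Product: 15 benzyl 4-hydroxy-2-methoxy-6-pentylbenzoate
Conditions: BnBr (1.05 equiv), KHCO3, DMF, rt
Reagents that add atoms: benzyl bromide, BrCc1ccccc1
Why: Carboxylate O-alkylation (SN2): hydrogen carbonate ionises the acid but not the phenol, and alkylation on the carboxylate oxygen is not affected by the crowding at the carbonyl carbon.

Step 10
Reactants: 13 4-(benzyloxy)-2-methoxy-6-pentylbenzoic acid; 15 benzyl 4-hydroxy-2-methoxy-6-pentylbenzoate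
Product: 17 benzyl 4-{[4-(benzyloxy)-2-methoxy-6-pentylbenzoyl]oxy}-2-methoxy-6-pentylbenzoate, via mixed trifluoroacetic anhydride 16 (not isolated)
Conditions: (CF3CO)2O, toluene, 0 °C to rt
Reagents that add atoms: none
Why: Depside esterification through a mixed trifluoroacetic anhydride: the electron-rich aroyl group of 16 ionises to a linear acylium ion that acylates the phenol despite the two ortho substituents, and the ester-deactivated ring of 15 should resist C-acylation.

Step 11
Reactants: 17 benzyl 4-{[4-(benzyloxy)-2-methoxy-6-pentylbenzoyl]oxy}-2-methoxy-6-pentylbenzoate
Product: 18 4-O-demethylplanaic acid {4-[(4-hydroxy-2-methoxy-6-pentylbenzoyl)oxy]-2-methoxy-6-pentylbenzoic acid}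
Conditions: H2 (1 atm), Pd/C, EtOAc, rt
Reagents that add atoms: none
Why: Hydrogenolysis of the benzyl ether and the benzyl ester in one neutral operation; the inter-ring aryl ester is not a benzylic C–O bond and should survive.

## Compound list

1 | dimethyl 3-oxoglutarate (dimethyl 3-oxopentanedioate) | COC(=O)CC(=O)CC(=O)OC | starting material
2 | hexanoyl chloride | CCCCCC(=O)Cl | starting material
3 | dimethyl 2-hexanoyl-3-oxopentanedioate | CCCCCC(=O)C(C(=O)OC)C(=O)CC(=O)OC | intermediate
4 | methyl 4-hydroxy-2-oxo-6-pentyl-2H-pyran-5-carboxylate | CCCCCC1=C(C(=O)OC)C(O)=CC(=O)O1 | intermediate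
5 | methyl 4-methoxy-2-oxo-6-pentyl-2H-pyran-5-carboxylate | CCCCCC1=C(C(=O)OC)C(OC)=CC(=O)O1 | intermediate
6 | bromoacetaldehyde diethyl acetal (2-bromo-1,1-diethoxyethane) | CCOC(CBr)OCC | starting material
7 | benzyl alcohol | OCc1ccccc1 | starting material
8 | bromoacetaldehyde dibenzyl acetal [1,1-bis(benzyloxy)-2-bromoethane] | BrCC(OCc1ccccc1)OCc1ccccc1 | intermediate
9 | 1,1-bis(benzyloxy)ethene | C=C(OCc1ccccc1)OCc1ccccc1 | intermediate
10 | methyl 8,8-bis(benzyloxy)-5-methoxy-3-oxo-1-pentyl-2-oxabicyclo[2.2.2]oct-5-ene-6-carboxylate (racemic, not isolated) | CCCCCC12OC(=O)C(C(OC)=C1C(=O)OC)C(OCc3ccccc3)(OCc3ccccc3)C2 | intermediate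
11 | methyl 4,4-bis(benzyloxy)-6-methoxy-2-pentylcyclohexa-1,5-diene-1-carboxylate (not isolated) | CCCCCC1=C(C(=O)OC)C(OC)=CC(OCc2ccccc2)(OCc2ccccc2)C1 | intermediate
12 | methyl 4-(benzyloxy)-2-methoxy-6-pentylbenzoate | CCCCCc1cc(OCc2ccccc2)cc(OC)c1C(=O)OC | intermediate
13 | 4-(benzyloxy)-2-methoxy-6-pentylbenzoic acid | CCCCCc1cc(OCc2ccccc2)cc(OC)c1C(=O)O | intermediate
14 | 4-hydroxy-2-methoxy-6-pentylbenzoic acid | CCCCCc1cc(O)cc(OC)c1C(=O)O | intermediate
15 | benzyl 4-hydroxy-2-methoxy-6-pentylbenzoate | CCCCCc1cc(O)cc(OC)c1C(=O)OCc1ccccc1 | intermediate
16 | 4-(benzyloxy)-2-methoxy-6-pentylbenzoic trifluoroacetic anhydride (not isolated) | CCCCCc1cc(OCc2ccccc2)cc(OC)c1C(=O)OC(=O)C(F)(F)F | intermediate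
17 | benzyl 4-{[4-(benzyloxy)-2-methoxy-6-pentylbenzoyl]oxy}-2-methoxy-6-pentylbenzoate | CCCCCc1cc(OC(=O)c2c(CCCCC)cc(OCc3ccccc3)cc2OC)cc(OC)c1C(=O)OCc1ccccc1 | intermediate
18 | 4-O-demethylplanaic acid {4-[(4-hydroxy-2-methoxy-6-pentylbenzoyl)oxy]-2-methoxy-6-pentylbenzoic acid} | CCCCCc1cc(OC(=O)c2c(CCCCC)cc(O)cc2OC)cc(OC)c1C(=O)O | target

## Step count and risks

Total: 11 steps. Longest linear sequence: 9 steps (1, 2, 3, 6, 7, 8, 9, 10, 11, from dimethyl 3-oxoglutarate). The ketene acetal branch (steps 4 and 5) joins at step 6.

**Step 6 (key step).** The most likely failure is that cycloaddition to the electron-rich 4-methoxy diene is slower than thermal loss of the ketene acetal. The acetal can be lost by oxygen-to-carbon benzyl migration, or by hydrolysis and oligomerisation started by traces of acid. A lesser risk is incomplete elimination of benzyl alcohol from the cyclohexadiene, which a brief treatment with catalytic acid after the thermolysis should complete.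

The fallback sets out from 5 and returns at 12:
- Pyranone 5 is heated in an excess of commercial, thermally robust 1,1-dimethoxyethene. The same cycloaddition, CO2 loss and alcohol elimination give methyl 2,4-dimethoxy-6-pentylbenzoate F1.
- BBr3 in CH2Cl2 (−78 °C to rt) removes both aryl methyl groups to give methyl 2,4-dihydroxy-6-pentylbenzoate F2.
- Benzyl bromide and K2CO3 in acetone alkylate only the 4-hydroxyl, because the 2-hydroxyl is hydrogen-bonded to the ester. This gives methyl 4-(benzyloxy)-2-hydroxy-6-pentylbenzoate F3 (identical in structure with A9).
- MeI and K2CO3 in DMF methylate the remaining phenol to give 12.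

This keeps the pyranone ring synthesis but differentiates the oxygens by chelation-controlled alkylation, at the cost of three more steps.

**Step 7.** Dealkylation may stall, or iodide may also attack the C2 methyl ether, which lithium chelation to the neighbouring carboxyl group activates. The fallback sets out from 12 and returns at 13, changing the oxidation level instead of cleaving the ester:
- LiAlH4 in THF (0 °C), small enough to reach the hindered carbonyl, gives [4-(benzyloxy)-2-methoxy-6-pentylphenyl]methanol F4.
- MnO2 in CH2Cl2 gives 4-(benzyloxy)-2-methoxy-6-pentylbenzaldehyde F5.
- Pinnick oxidation (NaClO2, NaH2PO4, 2-methyl-2-butene, tBuOH–water) gives acid 13.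

**Step 10.** The acylium ion may be diverted into C-acylation of an electron-rich ring (ketone formation), or the phenol may be consumed by trifluoroacetylation. The fallback sets out from 13 and returns at 17, replacing the acidic acylium path by an acid chloride and a phenoxide:
- 1-Chloro-N,N,2-trimethylprop-1-en-1-amine in CH2Cl2 at rt gives 4-(benzyloxy)-2-methoxy-6-pentylbenzoyl chloride F6 under neutral conditions.
- The sodium salt of 15 (NaH, THF) is acylated with F6 to give 17.

**Step 2.** In concentrated acid the tricarbonyl compound may undergo retro-Claisen loss of the hexanoyl group, or the ring ester may be hydrolysed and decarboxylated. The fallback sets out from 2, returns at 4 and replaces steps 1 and 2: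
- Potassium methyl malonate is acylated with 2 (MgCl2, Et3N, MeCN) with decarboxylation to give methyl 3-oxooctanoate F7.
- Malonyl dichloride (CH2Cl2, rt to 40 °C) acylates the α-carbon of F7 and the enol oxygen to close the same hydroxypyranone 4, a known annulation of β-keto esters.

## Further compounds

F1 | step 6 | methyl 2,4-dimethoxy-6-pentylbenzoate | CCCCCc1cc(OC)cc(OC)c1C(=O)OC
F2 | step 6 | methyl 2,4-dihydroxy-6-pentylbenzoate | CCCCCc1cc(O)cc(O)c1C(=O)OC
F3 | step 6 | methyl 4-(benzyloxy)-2-hydroxy-6-pentylbenzoate | CCCCCc1cc(OCc2ccccc2)cc(O)c1C(=O)OC
F4 | step 7 | [4-(benzyloxy)-2-methoxy-6-pentylphenyl]methanol | CCCCCc1cc(OCc2ccccc2)cc(OC)c1CO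
F5 | step 7 | 4-(benzyloxy)-2-methoxy-6-pentylbenzaldehyde | CCCCCc1cc(OCc2ccccc2)cc(OC)c1C=O
F6 | step 10 | 4-(benzyloxy)-2-methoxy-6-pentylbenzoyl chloride | CCCCCc1cc(OCc2ccccc2)cc(OC)c1C(=O)Cl
F7 | step 2 | methyl 3-oxooctanoate | CCCCCC(=O)CC(=O)OC
A1 | alternative 1 | benzyl 4-[(4-hydroxy-2-methoxy-6-pentylbenzoyl)oxy]-2-methoxy-6-pentylbenzoate | CCCCCc1cc(OC(=O)c2c(CCCCC)cc(O)cc2OC)cc(OC)c1C(=O)OCc1ccccc1
A2 | alternative 1 | benzyl 2-methoxy-4-(oct-2-ynoyloxy)-6-pentylbenzoate | CCCCCC#CC(=O)Oc1cc(CCCCC)c(C(=O)OCc2ccccc2)c(OC)c1
A3 | alternative 1 | 1,1-dimethoxy-3-(trimethylsilyloxy)buta-1,3-diene | C=C(O[Si](C)(C)C)C=C(OC)OC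
A4 | alternative 1 | oct-2-ynoic acid | CCCCCC#CC(=O)O
A5 | alternative 2 | 2-methoxy-6-pentyl-4-[tri(propan-2-yl)silyloxy]benzoic acid | CCCCCc1cc(O[Si](C(C)C)(C(C)C)C(C)C)cc(OC)c1C(=O)O
A6 | alternative 2 | (3-fluoro-5-methoxyphenoxy)tri(propan-2-yl)silane | COc1cc(F)cc(O[Si](C(C)C)(C(C)C)C(C)C)c1
A7 | alternative 2 | pentylmagnesium bromide | CCCCC[Mg]Br
A8 | alternative 2 | 3-methoxy-5-[tri(propan-2-yl)silyloxy]benzyne | COC1=CC(O[Si](C(C)C)(C(C)C)C(C)C)=CC#C1
A9 | alternative 3 | methyl 4-(benzyloxy)-2-hydroxy-6-pentylbenzoate | CCCCCc1cc(OCc2ccccc2)cc(O)c1C(=O)OC
A10 | alternative 3 | methyl (E)-3-(2-diazoacetyl)oct-2-enoate | CCCCC/C(=C\C(=O)OC)C(=O)C=[N+]=[N-]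
A11 | alternative 3 | benzyl ethynyl ether [(ethynyloxy)methyl]benzene | C#COCc1ccccc1
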